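**One-step world.** If substrate met free catalyst in one step and left as product, the run would be pseudo-first-order. Then ln S would fall with time t at a slope k = κC, where S is the substrate, C the free catalyst charged and κ a constant, and the order in free catalyst would be one.

| flask | substrate | reagent | capture agent | free catalyst | added ligand | remark |
|---|---|---|---|---|---|---|
| autumn | 1.1 M | 1.04 M | 0.055 M | 31 mM | 45 mM | run made earlier |
| spring | 1.1 M | 1.04 M | 0.055 M | 48 mM | 45 mM | run made earlier |
| summer | 1.1 M | 1.6 M | 0.055 M | 22 mM | 45 mM | run made earlier |
| flask | 1.1 M | 1.04 M | 0.0550 M | 22 mM | 45 mM |  |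

| run | time / min | product / % | substrate / % |
|---|---|---|---|
| autumn | 2.00 | 9.2 | 90.9 |
| autumn | 4.00 | 15.4 | 83.9 |
| autumn | 10.0 | 34.4 | 63.7 |
| autumn | 25.0 | 60.4 | 38.3 |
| spring | 3.00 | 19.1 | 79.8 |
| spring | 8.00 | 39.9 | 57.7 |
| spring | 15.0 | 58.8 | 38.5 |
| spring | 25.0 | 74.9 | 23.0 |
| summer | 3.00 | 10.2 | 90.3 |
| summer | 8.00 | 22.8 | 75.9 |
| summer | 15.0 | 38.0 | 62.2 |
| summer | 25.0 | 53.0 | 45.9 |

(each reading ± 0.5 percentage points)

- apparent order in reagent when 50 % of the substrate are converted (percent change of the rate of making product for one percent more reagent charged)
- apparent order in free catalyst when 50 % of the substrate are converted (percent change of the rate of making product for one percent more free catalyst charged)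



**The border.** Over the readings bracketing 50 % conversion, k is 0.0339 min⁻¹ in the autumn run and 0.0578 min⁻¹ in the spring run. These rise by a factor 1.71, more than the factor 1.55 in free catalyst, so the rule stops here. Suppose the same small amount of catalyst leaves work with each turnover; catalyst lost then follows substrate converted, and k = κ(C − D). The line through both runs gives D = 6.86 mM, the catalyst debt: the catalyst out of work at 50 % conversion, taken as the same sum for either charge.

This reading is 14.3 % of the spring charge but 31.2 % of the flask's, and the order in free catalyst becomes C/(C − D), or 1.45 for the flask. The flask's k then reckons to 0.0213 min⁻¹. Against 0.0304 min⁻¹ in the summer run, with equal catalyst and more reagent, the order in reagent reckons to 0.828.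

**The forecast.** The forecast gives 0.5 for reagent (0.25 to 0.75) and 1 for free catalyst (0.85 to 1.2), holding that “Autumn and spring agree, so the catalyst order is about 1”. The reckoning above lies higher on both.

**The result.** The flask gives 0.78 in reagent and 1.4 in free catalyst.

    substrate + free catalyst → catalyst intermediate A (k = 0.0412 L mol⁻¹ s⁻¹)
    reagent + catalyst intermediate A → catalyst intermediate B (k = 0.217 L mol⁻¹ s⁻¹)
    catalyst intermediate B → released group + catalyst intermediate C (k = 1.26 s⁻¹)
    catalyst intermediate C ⇌ free catalyst + product (K = 2.50 M, k = 14.2 s⁻¹)
    free catalyst + added ligand ⇌ idle complex (K = 8.70 L mol⁻¹, k = 0.745 L mol⁻¹ s⁻¹)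
    catalyst intermediate A + capture agent → trapped intermediate (k = 0.0341 L mol⁻¹ s⁻¹)

**The debt.** One reason is the capture of catalyst intermediate A: in the run without that step, the flask's order in free catalyst is 1.0 instead of 1.4. At 20.0 min, with product at 42.5 %, trapped intermediate already holds 22.5 % of the flask's catalyst, or 4.95 mM. For the run with twice the flask's free catalyst, subtracting the debt from both charges gives a factor 2.45 on the rate, and that run gives 2.42.

(The numbers in the tables stem from a simulated flask for substances that don't exist.)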